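**Strategy.** The route rests on disconnecting the O1–C2 bond of the flavan pyran (ring E). The key step exploits two features: O1 is a phenolic oxygen of the flavan benzo ring D lying para to the biaryl carbon C6, and C2 is a benzylic carbinol carbon. A 3-(2,6-dibenzyloxy-4-hydroxyphenyl)flavone is therefore locally symmetric, so ortho-formylation and chain extension can give one constitution only and leave O1 as the sole free phenol. An intramolecular Mitsunobu etherification then closes ring E and, by inversion of an (R)-carbinol set through asymmetric transfer hydrogenation, delivers (2S) in one operation. The precursor is an open-chain hexabenzylated 3-arylflavone carbinol; hydrogenolysis finishes the synthesis.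

Key step: step 9

Ring names: flavone unit A (benzo), C (pyranone), B (aryl); flavan unit D (benzo), E (pyran), F (aryl). Flavan atoms are numbered O1, C2 … C8a.

Assumption: the C3(flavone)–C6(flavan) biaryl axis carries no assigned configuration and is taken as not configurationally fixed, so C2 is the only stereocenter to control.

**Step 1**
Reactants: 1 apigenin
Product: 2 5,7-bis(benzyloxy)-2-[4-(benzyloxy)phenyl]-4H-chromen-4-one
Conditions: BnBr (4 equiv), K2CO3, DMF, 80 °C
Reagents that add atoms: benzyl bromide, BrCc1ccccc1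
Why: Williamson etherification; heating in DMF should overcome the hydrogen bond of the 5-OH to C4=O, so that all three phenols are benzylated.

**Step 2**
Reactants: 2 5,7-bis(benzyloxy)-2-[4-(benzyloxy)phenyl]-4H-chromen-4-one
Product: 4 5,7-bis(benzyloxy)-2-[4-(benzyloxy)phenyl]-3-iodo-4H-chromen-4-one, via 3-lithiochromone 3 (not isolated)
Conditions: LiN(iPr)2, THF, −78 °C; then I2, −78 °C to rt
Reagents that add atoms: iodine, II
Why: Directed lithiation/iodination; C3–H is the most acidic C–H of a flavone (vinylic, next to C4=O, which chelates lithium), so iodine should enter at C3 only.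

**Step 3**
Reactants: 5 3,5-bis(benzyloxy)phenol
Product: 6 [3,5-bis(benzyloxy)phenoxy]triisopropylsilane
Conditions: iPr3SiCl, imidazole, DMF, rt
Reagents that add atoms: triisopropylsilyl chloride, CC(C)[Si](Cl)(C(C)C)C(C)C
Why: Standard silylation; the bulky, poorly coordinating silyl ether marks the future O1 and shields its two ortho positions in the next step.

**Step 4**
Reactants: 6 [3,5-bis(benzyloxy)phenoxy]triisopropylsilane (1.3 equiv); 4 5,7-bis(benzyloxy)-2-[4-(benzyloxy)phenyl]-3-iodo-4H-chromen-4-one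
Product: 9 5,7-bis(benzyloxy)-2-[4-(benzyloxy)phenyl]-3-[2,6-bis(benzyloxy)-4-(triisopropylsilyloxy)phenyl]-4H-chromen-4-one, via aryllithium 7 (not isolated), via arylzinc chloride 8 (not isolated)
Conditions: n-BuLi, THF, 0 °C; ZnCl2, THF, 0 °C to rt; then 4, Pd2(dba)3 (2 mol %), RuPhos (8 mol %), THF, 65 °C
Reagents that add atoms: none
Why: Directed ortho-metalation at the C–H flanked by the two benzyloxy groups (cooperative coordination, silyloxy side shielded), then Negishi cross-coupling, in which a dialkylbiarylphosphine on palladium should allow the tetra-ortho-substituted biaryl to form and the arylzinc tolerates the chromone carbonyl.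

**Step 5**
Reactants: 9 silyl-protected biaryl
Product: 10 5,7-bis(benzyloxy)-2-[4-(benzyloxy)phenyl]-3-[2,6-bis(benzyloxy)-4-hydroxyphenyl]-4H-chromen-4-one
Conditions: Bu4NF, AcOH, THF, 0 °C to rt
Reagents that add atoms: none
Why: Fluoride-mediated desilylation driven by the Si–F bond; acetic acid buffers the phenoxide so the chromone is not exposed to base.

**Step 6**
Reactants: 10 biaryl phenol
Product: 11 2,4-bis(benzyloxy)-3-{5,7-bis(benzyloxy)-2-[4-(benzyloxy)phenyl]-4-oxo-4H-chromen-3-yl}-6-hydroxybenzaldehyde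
Conditions: MgCl2, Et3N, (CH2O)n, MeCN, reflux; then cold 1 M HCl
Reagents that add atoms: paraformaldehyde (formaldehyde unit), C=O
Why: Casnati–Skattebøl magnesium-mediated ortho-formylation; the magnesium phenoxide delivers formaldehyde to an ortho carbon only, and the two ortho positions of ring D are equivalent, so a single aldehyde should result.

**Step 7**
Reactants: 11 salicylaldehyde; 12 1-[4-(benzyloxy)phenyl]ethan-1-one
Product: 13 (E)-3-(2,4-bis(benzyloxy)-3-{5,7-bis(benzyloxy)-2-[4-(benzyloxy)phenyl]-4-oxo-4H-chromen-3-yl}-6-hydroxyphenyl)-1-[4-(benzyloxy)phenyl]prop-2-en-1-one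
Conditions: KOH, EtOH/THF, rt
Reagents that add atoms: none
Why: Claisen–Schmidt condensation of a non-enolizable aldehyde with a methyl ketone, the E-enone arising by E1cB dehydration; the hindered 2,3-diarylchromone should resist hydroxide at room temperature.

**Step 8**
Reactants: 13 chalcone
Product: 15 3-{2,6-bis(benzyloxy)-3-[(3R)-3-[4-(benzyloxy)phenyl]-3-hydroxypropyl]-4-hydroxyphenyl}-5,7-bis(benzyloxy)-2-[4-(benzyloxy)phenyl]-4H-chromen-4-one, via dihydrochalcone ketone 14 (not isolated)
Conditions: RuCl(p-cymene)[(R,R)-TsDPEN] (2 mol %), HCO2H/Et3N (5:2), CH2Cl2, 35 °C, dark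
Reagents that add atoms: none
Why: Noyori–Ikariya asymmetric transfer hydrogenation; the ruthenium hydride should first reduce the enone C=C by conjugate addition and then the aryl ketone through the outer-sphere six-membered transition state, in which the CH–π contact of p-cymene with ring F makes the (R,R)-ligand give the (R)-carbinol, as with acetophenone.

**Step 9 (key step)**
Reactants: 15 (R)-carbinol
Product: 16 5,7-bis(benzyloxy)-2-[4-(benzyloxy)phenyl]-3-{(2S)-5,7-bis(benzyloxy)-2-[4-(benzyloxy)phenyl]chroman-6-yl}-4H-chromen-4-one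
Conditions: PPh3, DIAD, toluene, 0 °C
Reagents that add atoms: none
Why: PPh3 and DIAD form the betaine, which deprotonates the ring D phenol and turns the C2 hydroxyl into an alkoxyphosphonium leaving group; the tethered phenoxide O1 then displaces Ph3P=O from the back side. The closest known reaction type is the intramolecular Mitsunobu etherification that closes 2-arylchromans from 1-aryl-3-(2-hydroxyaryl)propan-1-ols. Ring E closes in the 6-exo-tet mode. No new stereocenter is created: C2 is inverted, so the (R)-carbinol set by the (R,R)-TsDPEN ligand in step 8 should become (2S). Two selectivities are needed: O1 against the other ring D oxygens, secured because O1 (para to the biaryl carbon) is the only free phenol in 15, and SN2 against ionization of the 4-benzyloxybenzylic centre, favoured by the high effective molarity of a six-membered closure in non-polar toluene at low temperature.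

**Step 10**
Reactants: 16 hexabenzyl flavan–flavone
Product: 17 5,7-dihydroxy-2-(4-hydroxyphenyl)-3-[(2S)-5,7-dihydroxy-2-(4-hydroxyphenyl)chroman-6-yl]-4H-chromen-4-one
Conditions: H2 (1 atm), Pd/C (10 %), THF/MeOH, rt
Reagents that add atoms: none
Why: Hydrogenolysis of six benzyl ethers under neutral conditions; the tetrasubstituted chromone alkene and the cyclic C2–O1 ether should react much more slowly, so C2 stays (S).

**Compound list**

1 | apigenin | O=c1cc(-c2ccc(O)cc2)oc2cc(O)cc(O)c12 | starting material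
2 | 5,7-bis(benzyloxy)-2-[4-(benzyloxy)phenyl]-4H-chromen-4-one | O=c1cc(-c2ccc(OCc3ccccc3)cc2)oc2cc(OCc3ccccc3)cc(OCc3ccccc3)c12 | intermediate
3 | 3-lithio derivative of 2 | O=c1c([Li])c(-c2ccc(OCc3ccccc3)cc2)oc2cc(OCc3ccccc3)cc(OCc3ccccc3)c12 | intermediate
4 | 5,7-bis(benzyloxy)-2-[4-(benzyloxy)phenyl]-3-iodo-4H-chromen-4-one | O=c1c(I)c(-c2ccc(OCc3ccccc3)cc2)oc2cc(OCc3ccccc3)cc(OCc3ccccc3)c12 | intermediate
5 | 3,5-bis(benzyloxy)phenol | Oc1cc(OCc2ccccc2)cc(OCc2ccccc2)c1 | starting material
6 | [3,5-bis(benzyloxy)phenoxy]triisopropylsilane | CC(C)[Si](Oc1cc(OCc2ccccc2)cc(OCc2ccccc2)c1)(C(C)C)C(C)C | intermediate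
7 | [2,6-bis(benzyloxy)-4-(triisopropylsilyloxy)phenyl]lithium | CC(C)[Si](Oc1cc(OCc2ccccc2)c([Li])c(OCc2ccccc2)c1)(C(C)C)C(C)C | intermediate
8 | [2,6-bis(benzyloxy)-4-(triisopropylsilyloxy)phenyl]zinc chloride | CC(C)[Si](Oc1cc(OCc2ccccc2)c([Zn]Cl)c(OCc2ccccc2)c1)(C(C)C)C(C)C | intermediate
9 | 5,7-bis(benzyloxy)-2-[4-(benzyloxy)phenyl]-3-[2,6-bis(benzyloxy)-4-(triisopropylsilyloxy)phenyl]-4H-chromen-4-one | O=c1c(-c2c(OCc3ccccc3)cc(O[Si](C(C)C)(C(C)C)C(C)C)cc2OCc2ccccc2)c(-c2ccc(OCc3ccccc3)cc2)oc2cc(OCc3ccccc3)cc(OCc3ccccc3)c12 | intermediate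
10 | 5,7-bis(benzyloxy)-2-[4-(benzyloxy)phenyl]-3-[2,6-bis(benzyloxy)-4-hydroxyphenyl]-4H-chromen-4-one | O=c1c(-c2c(OCc3ccccc3)cc(O)cc2OCc2ccccc2)c(-c2ccc(OCc3ccccc3)cc2)oc2cc(OCc3ccccc3)cc(OCc3ccccc3)c12 | intermediate
11 | 2,4-bis(benzyloxy)-3-{5,7-bis(benzyloxy)-2-[4-(benzyloxy)phenyl]-4-oxo-4H-chromen-3-yl}-6-hydroxybenzaldehyde | O=Cc1c(O)cc(OCc2ccccc2)c(-c2c(-c3ccc(OCc4ccccc4)cc3)oc3cc(OCc4ccccc4)cc(OCc4ccccc4)c3c2=O)c1OCc1ccccc1 | intermediate
12 | 1-[4-(benzyloxy)phenyl]ethan-1-one | CC(=O)c1ccc(OCc2ccccc2)cc1 | starting material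
13 | (E)-chalcone from 11 and 12 | O=C(/C=C/c1c(O)cc(OCc2ccccc2)c(-c2c(-c3ccc(OCc4ccccc4)cc3)oc3cc(OCc4ccccc4)cc(OCc4ccccc4)c3c2=O)c1OCc1ccccc1)c1ccc(OCc2ccccc2)cc1 | intermediate
14 | dihydrochalcone ketone (C=C of 13 reduced) | O=C(CCc1c(O)cc(OCc2ccccc2)c(-c2c(-c3ccc(OCc4ccccc4)cc3)oc3cc(OCc4ccccc4)cc(OCc4ccccc4)c3c2=O)c1OCc1ccccc1)c1ccc(OCc2ccccc2)cc1 | intermediate
15 | (R)-carbinol, 3-{2,6-bis(benzyloxy)-3-[(3R)-3-[4-(benzyloxy)phenyl]-3-hydroxypropyl]-4-hydroxyphenyl}-5,7-bis(benzyloxy)-2-[4-(benzyloxy)phenyl]-4H-chromen-4-one | O[C@H](CCc1c(O)cc(OCc2ccccc2)c(-c2c(-c3ccc(OCc4ccccc4)cc3)oc3cc(OCc4ccccc4)cc(OCc4ccccc4)c3c2=O)c1OCc1ccccc1)c1ccc(OCc2ccccc2)cc1 | intermediate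
16 | hexabenzyl ether of the target, (2S)-flavan | O=c1c(-c2c(OCc4ccccc4)cc3c(c2OCc2ccccc2)CC[C@@H](c2ccc(OCc4ccccc4)cc2)O3)c(-c2ccc(OCc3ccccc3)cc2)oc2cc(OCc3ccccc3)cc(OCc3ccccc3)c12 | intermediate
17 | 5,7-dihydroxy-2-(4-hydroxyphenyl)-3-[(2S)-5,7-dihydroxy-2-(4-hydroxyphenyl)chroman-6-yl]-4H-chromen-4-one | O=c1c(-c2c(O)cc3c(c2O)CC[C@@H](c2ccc(O)cc2)O3)c(-c2ccc(O)cc2)oc2cc(O)cc(O)c12 | target

**Step count.** Total: 10 steps. Longest linear sequence: 9 steps (steps 1, 2, 4, 5, 6, 7, 8, 9, 10, from apigenin).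

**Steps most likely to fail**

Step 9. The activated C2–O bond may ionize to a 4-benzyloxybenzylic cation before back-side attack, which would erode enantiopurity or lead to elimination to the styrene. The fallback sets out from 13. The alkene alone is hydrogenated (H2, Pd/C poisoned with Ph2S, EtOAc) and ketone 14 is isolated. Acid-catalysed cyclodehydration (p-TsOH cat., toluene, reflux with water removal) should give 5,7-bis(benzyloxy)-2-[4-(benzyloxy)phenyl]-3-{5,7-bis(benzyloxy)-2-[4-(benzyloxy)phenyl]-4H-chromen-6-yl}-4H-chromen-4-one F1. Iridium-catalysed asymmetric hydrogenation of its C2=C3 enol ether ([Ir(cod)(tBu-PHOX)]BArF, H2 50 bar, CH2Cl2) should then give the flavan; the ligand enantiomer is chosen on a model 2-aryl-4H-chromene for the (2S) sense. The fallback comes back to the route at 16.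

Step 8. Hydride may be delivered to the carbonyl before the alkene, leaving an allylic alcohol that is not reduced further, or reduction of the electron-rich aryl ketone may stall. The fallback sets out from 13 and makes no compound outside the list (F0). The alkene is hydrogenated selectively (H2, Pd/C with Ph2S, EtOAc) to isolated 14. Corey–Bakshi–Shibata reduction ((S)-Me-CBS oxazaborolidine, BH3·SMe2 in excess for the free phenol, THF, −20 °C) should then give the (R)-carbinol. It comes back at 15.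

Step 4. Deprotonation may occur at a benzylic OCH2 (followed by Wittig rearrangement) and not at the ring C–H, or transmetalation and reductive elimination may be slow at the tetra-ortho-substituted biaryl. The fallback sets out from 6. Electrophilic bromination para to the silyloxy group (NBS, MeCN, 0 °C) should give [4-bromo-3,5-bis(benzyloxy)phenoxy]triisopropylsilane F2. Bromine–lithium exchange (t-BuLi, THF, −78 °C) gives 7, which is trapped with B(OMe)3 and hydrolysed to [2,6-bis(benzyloxy)-4-(triisopropylsilyloxy)phenyl]boronic acid F3. Suzuki–Miyaura coupling of F3 with 4 (Pd(OAc)2, SPhos, K3PO4, toluene/H2O, 90 °C) comes back at 9.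

**Further compounds**

F1 | step 9 | 5,7-bis(benzyloxy)-2-[4-(benzyloxy)phenyl]-3-{5,7-bis(benzyloxy)-2-[4-(benzyloxy)phenyl]-4H-chromen-6-yl}-4H-chromen-4-one | O=c1c(-c2c(OCc4ccccc4)cc3c(c2OCc2ccccc2)CC=C(c2ccc(OCc4ccccc4)cc2)O3)c(-c2ccc(OCc3ccccc3)cc2)oc2cc(OCc3ccccc3)cc(OCc3ccccc3)c12
F0 | step 8 | none | none
F2 | step 4 | [4-bromo-3,5-bis(benzyloxy)phenoxy]triisopropylsilane | CC(C)[Si](Oc1cc(OCc2ccccc2)c(Br)c(OCc2ccccc2)c1)(C(C)C)C(C)C
F3 | step 4 | [2,6-bis(benzyloxy)-4-(triisopropylsilyloxy)phenyl]boronic acid | CC(C)[Si](Oc1cc(OCc2ccccc2)c(B(O)O)c(OCc2ccccc2)c1)(C(C)C)C(C)C
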